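A direct plan would condense 2,5-dibromobenzaldehyde A1 with ethyl azidoacetate A2 to ethyl (Z)-2-azido-3-(2,5-dibromophenyl)acrylate A3 and would close the pyrrole ring by Hemetsberger–Knittel thermolysis to ethyl 4,7-dibromo-1H-indole-2-carboxylate A4.
It would then saponify A4 to 4,7-dibromo-1H-indole-2-carboxylic acid A5, decarboxylate this to 4,7-dibromo-1H-indole A6 and brominate with NBS through 3,4,7-tribromo-1H-indole A7 to the target.
Its weakest points would be the following.
(a) The azide condensation and thermolysis: an excess of a small organic azide and a nitrene generated near 140 °C would limit the scale, and the ortho bromine would slow the condensation.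
(b) The saponification and the Cu/quinoline decarboxylation near 215 °C: two steps that would only remove a carboxyl group needed for ring closure and would put the aryl bromides at risk.
(c) The second electrophilic bromination, at C2 of an NH 3-bromoindole: it would be slower than the first and would compete with oxidation to oxindole-type products.

The proposed route builds the benzene ring last, onto a purchased pyrrole. Because C4 and C7, the benzo carbons flanking the ring fusion, both carry bromine, C3a–C4 and C7–C7a can be formed by an inverse-electron-demand Diels–Alder reaction of 2,5-dibromothiophene 1,1-dioxide with the C4=C5 bond of an N-Boc-2-silyloxypyrrole, followed by SO2 extrusion and dehydrogenation. In one operation the diene delivers C4 to C7 with both bromines in place, and the dienophile delivers N1, C2, C3 and a C2 oxygen that later becomes bromine. No azide or nitrene is used, no carboxyl group must be removed, and the only electrophilic bromination left is the easy one at C3.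

Key step: step 2

Remark: compound 3 is taken as a commercial reagent; the target is achiral, so the transient stereocentres of 4 and 5 need no control.

Step 1
Reactants: 1 2,5-dibromothiophene
Product: 2 2,5-dibromothiophene 1,1-dioxide
Conditions: (CF3CO)2O (excess), 50% aq. H2O2 (3 equiv), CH2Cl2, 0 °C → rt, 12 h; cold aq. NaHCO3 wash
Reagents that add atoms: hydrogen peroxide, OO (delivered as trifluoroperacetic acid, OOC(=O)C(F)(F)F, formed in situ)
Why: Trifluoroperacetic acid is electrophilic enough to take the electron-poor sulfur of a 2,5-dihalothiophene through the sulfoxide to the sulfone (peracid sulfide-to-sulfone oxidation), and the two α-bromines slow the [4+2] self-dimerisation that destroys less substituted thiophene dioxides.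

Step 2
Reactants: 2 2,5-dibromothiophene 1,1-dioxide; 3 tert-butyl 2-[(tert-butyldimethylsilyl)oxy]-1H-pyrrole-1-carboxylate (1.5 equiv)
Product: 6 tert-butyl 4,7-dibromo-2-[(tert-butyldimethylsilyl)oxy]-1H-indole-1-carboxylate, via SO2-bridged cycloadduct 4 (not isolated), via cis-3a,7a-dihydroindole 5 (not isolated)
Conditions: toluene, 90 °C, N2 (−SO2); then DDQ (1.1 equiv), 0 °C → rt, 1 h; filtration through basic Al2O3, crude 6 used directly
Reagents that add atoms: none
Why: Proposed new method: the LUMO of diene 2, lowered by the sulfonyl group and both bromines, should engage the HOMO of 3 in an inverse-electron-demand Diels–Alder reaction at the C4=C5 bond, whose C5 is the most nucleophilic carbon of a 2-silyloxypyrrole, so that the two CBr termini of 2 bond to C5 and C4 of 3 and the six-membered carbocycle closes by an intermolecular, suprafacial [4+2] cycloaddition (possibly asynchronous, C5 first). The bridged sulfone 4 should extrude SO2 cheletropically at the reaction temperature to give diene 5, and DDQ should then abstract hydride from the doubly allylic C3a–H or the N-substituted C7a–H and, after proton loss, leave the benzene ring with bromine at exactly C4 and C7. The closest known reaction type is the Diels–Alder/SO2 extrusion/dehydrogenation benzannulation of halogenated thiophene 1,1-dioxides with enol ethers, enamines and cycloalkenes, together with the use of furan and indole C2=C3 bonds as 2π partners of electron-poor dienes. The cis stereocentres at C3a and C7a and the two bridgeheads follow from the suprafacial addition, are formed as a racemic endo/exo mixture and are all erased on aromatisation, so no stereocontrol is needed. The step needs site selectivity for C4=C5 over C2=C3 of 3, which the fully substituted, OSi- and NBoc-bearing C2 should secure on steric grounds, and it needs no regiocontrol because 2 is symmetric. It also needs cycloaddition to outrun vinylogous Michael addition and a second addition to the ketene aminal bond of 5, which the absence of a Lewis acid, the excess of 3 and the congestion around C2=C3 of 5 should favour.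

Step 3
Reactants: 6 tert-butyl 4,7-dibromo-2-[(tert-butyldimethylsilyl)oxy]-1H-indole-1-carboxylate
Product: 7 4,7-dibromoindolin-2-one (4,7-dibromooxindole)
Conditions: TFA/CH2Cl2 1:2, 0 °C → rt, 2 h; aqueous work-up
Reagents that add atoms: none
Why: Acid should protonate the silyl ketene aminal at C3 (protodesilylation of a silyl enol ether to the lactam) and cleave the N-Boc carbamate by loss of the tert-butyl cation and decarboxylation, while the aryl bromides are inert.

Step 4
Reactants: 7 4,7-dibromoindolin-2-one
Product: 8 2,4,7-tribromo-1H-indole
Conditions: POBr3 (2.5 equiv), imidazole (1.2 equiv), ClCH2CH2Cl, reflux, 4 h; ice-water quench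
Reagents that add atoms: phosphorus oxybromide, O=P(Br)(Br)Br
Why: The lactam oxygen should be phosphorylated, bromide should add to the activated C2 and expel dibromophosphate, and the 2-bromo-3H-indole should tautomerise to the aromatic 2-bromoindole (Vilsmeier-type deoxybromination of an oxindole through its imidoyl bromide); the two benzo bromines should make the product less acid-sensitive than 2-bromoindole itself.

Step 5
Reactants: 8 2,4,7-tribromo-1H-indole
Product: 9 2,3,4,7-tetrabromo-1H-indole
Conditions: NBS (1.05 equiv), DMF, 0 °C, dark, 1 h; aq. Na2S2O3 work-up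
Reagents that add atoms: N-bromosuccinimide, O=C1CCC(=O)N1Br
Why: Electrophilic aromatic substitution should take place at C3, the only free and the most nucleophilic pyrrole position (σ-complex stabilised by nitrogen), while the doubly brominated benzo ring is deactivated.

**Compound list**
1 | 2,5-dibromothiophene | Brc1ccc(Br)s1 | starting material
2 | 2,5-dibromothiophene 1,1-dioxide | O=S1(=O)C(Br)=CC=C1Br | intermediate
3 | tert-butyl 2-[(tert-butyldimethylsilyl)oxy]-1H-pyrrole-1-carboxylate | CC(C)(C)OC(=O)n1cccc1O[Si](C)(C)C(C)(C)C | starting material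
4 | tert-butyl 4,7-dibromo-2-[(tert-butyldimethylsilyl)oxy]-3a,4,7,7a-tetrahydro-4,7-epithio-1H-indole-1-carboxylate S,S-dioxide (cis-fused, racemic endo/exo mixture, not isolated) | CC(C)(C)OC(=O)N1C(O[Si](C)(C)C(C)(C)C)=CC2C1C3(Br)C=CC2(Br)S3(=O)=O | intermediate
5 | tert-butyl cis-4,7-dibromo-2-[(tert-butyldimethylsilyl)oxy]-3a,7a-dihydro-1H-indole-1-carboxylate (racemic, one enantiomer drawn, not isolated) | CC(C)(C)OC(=O)N1C(O[Si](C)(C)C(C)(C)C)=C[C@H]2[C@@H]1C(Br)=CC=C2Br | intermediate
6 | tert-butyl 4,7-dibromo-2-[(tert-butyldimethylsilyl)oxy]-1H-indole-1-carboxylate | CC(C)(C)OC(=O)n1c(O[Si](C)(C)C(C)(C)C)cc2c(Br)ccc(Br)c21 | intermediate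
7 | 4,7-dibromoindolin-2-one | O=C1Cc2c(Br)ccc(Br)c2N1 | intermediate
8 | 2,4,7-tribromo-1H-indole | Brc1cc2c(Br)ccc(Br)c2[nH]1 | intermediate
9 | 2,3,4,7-tetrabromo-1H-indole | Brc1[nH]c2c(Br)ccc(Br)c2c1Br | target

Total step count: 5. Longest linear sequence: 5.

Steps most likely to fail:

Step 2. The silyloxypyrrole may add to the sulfone as a vinylogous Michael donor without ring closure, may react as the 4π partner, or the first product may take up a second diene. The fallback sets out from 2 and comes back at 8. Compound 2 would be heated with tert-butyl 2,3-dihydro-1H-pyrrole-1-carboxylate F1, a plain electron-rich cyclic alkene of the class established as 2π partner for halogenated thiophene dioxides. The SO2-bridged cycloadduct F2 would lose SO2 to tert-butyl cis-4,7-dibromo-2,3,3a,7a-tetrahydro-1H-indole-1-carboxylate F3. DDQ in hot toluene would dehydrogenate this through tert-butyl 4,7-dibromoindoline-1-carboxylate F4 to tert-butyl 4,7-dibromo-1H-indole-1-carboxylate F5. LiN(i-Pr)2 at −78 °C would give, by carbamate-directed deprotonation, tert-butyl 4,7-dibromo-2-lithio-1H-indole-1-carboxylate F6, and BrCCl2CCl2Br would convert it into tert-butyl 2,4,7-tribromo-1H-indole-1-carboxylate F7. K2CO3 in MeOH would then remove the Boc group to give 8, which would enter step 5 as planned.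

Step 4. O-activation of the NH lactam may stay incomplete, or the NH 2-bromoindole may be lost to acid-induced oligomerisation or hydrolysis back to the oxindole during reaction and work-up. The fallback sets out from 7 and comes back at 9. Vilsmeier–Haack haloformylation of 7 (POBr3, DMF, CHCl3) would give 2,4,7-tribromo-1H-indole-3-carbaldehyde F8, a 2-bromoindole stabilised by the formyl group. Pinnick oxidation (NaClO2, NaH2PO4, 2-methyl-2-butene) would give 2,4,7-tribromo-1H-indole-3-carboxylic acid F9. Bromodecarboxylation with NBS in DMF (ipso attack at C3, loss of CO2) would give 9 directly.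

Step 1. The oxidation may stall at the sulfoxide, or the sulfone may be lost to dimerisation or degradation under the strongly acidic oxidising conditions. The fallback sets out from 1 and comes back at 2. Double bromine–lithium exchange of 1 with n-BuLi would give 2,5-dilithiothiophene F10, and Me3SiCl would give 2,5-bis(trimethylsilyl)thiophene F11. This electron-rich thiophene would be oxidised under mild conditions (mCPBA, CH2Cl2) to 2,5-bis(trimethylsilyl)thiophene 1,1-dioxide F12. Ipso-bromodesilylation with Br2 and AgBF4 would then give 2.

Further compounds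
F1 | step 2 | tert-butyl 2,3-dihydro-1H-pyrrole-1-carboxylate | CC(C)(C)OC(=O)N1CCC=C1
F2 | step 2 | tert-butyl 4,7-dibromo-2,3,3a,4,7,7a-hexahydro-4,7-epithio-1H-indole-1-carboxylate S,S-dioxide (cis-fused, racemic endo/exo mixture) | CC(C)(C)OC(=O)N1CCC2C1C3(Br)C=CC2(Br)S3(=O)=O
F3 | step 2 | tert-butyl cis-4,7-dibromo-2,3,3a,7a-tetrahydro-1H-indole-1-carboxylate (racemic, one enantiomer drawn) | CC(C)(C)OC(=O)N1CC[C@H]2[C@@H]1C(Br)=CC=C2Br
F4 | step 2 | tert-butyl 4,7-dibromoindoline-1-carboxylate | CC(C)(C)OC(=O)N1CCc2c(Br)ccc(Br)c21
F5 | step 2 | tert-butyl 4,7-dibromo-1H-indole-1-carboxylate | CC(C)(C)OC(=O)n1ccc2c(Br)ccc(Br)c21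
F6 | step 2 | tert-butyl 4,7-dibromo-2-lithio-1H-indole-1-carboxylate | [Li]c1cc2c(Br)ccc(Br)c2n1C(=O)OC(C)(C)C
F7 | step 2 | tert-butyl 2,4,7-tribromo-1H-indole-1-carboxylate | CC(C)(C)OC(=O)n1c(Br)cc2c(Br)ccc(Br)c21
F8 | step 4 | 2,4,7-tribromo-1H-indole-3-carbaldehyde | O=Cc1c(Br)[nH]c2c(Br)ccc(Br)c12
F9 | step 4 | 2,4,7-tribromo-1H-indole-3-carboxylic acid | OC(=O)c1c(Br)[nH]c2c(Br)ccc(Br)c12
F10 | step 1 | 2,5-dilithiothiophene | [Li]c1ccc([Li])s1
F11 | step 1 | 2,5-bis(trimethylsilyl)thiophene | C[Si](C)(C)c1ccc([Si](C)(C)C)s1
F12 | step 1 | 2,5-bis(trimethylsilyl)thiophene 1,1-dioxide | C[Si](C)(C)C1=CC=C([Si](C)(C)C)S1(=O)=O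
A1 | direct plan | 2,5-dibromobenzaldehyde | O=Cc1cc(Br)ccc1Br
A2 | direct plan | ethyl azidoacetate | CCOC(=O)CN=[N+]=[N-]
A3 | direct plan | ethyl (Z)-2-azido-3-(2,5-dibromophenyl)acrylate | CCOC(=O)/C(N=[N+]=[N-])=C/c1cc(Br)ccc1Br
A4 | direct plan | ethyl 4,7-dibromo-1H-indole-2-carboxylate | CCOC(=O)c1cc2c(Br)ccc(Br)c2[nH]1
A5 | direct plan | 4,7-dibromo-1H-indole-2-carboxylic acid | OC(=O)c1cc2c(Br)ccc(Br)c2[nH]1
A6 | direct plan | 4,7-dibromo-1H-indole | Brc1ccc(Br)c2[nH]ccc12
A7 | direct plan | 3,4,7-tribromo-1H-indole | Brc1c[nH]c2c(Br)ccc(Br)c12
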